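The earlier runs and the new flask are calculated on assumed constants; noise was put on by code.

The pitfall in these flasks is to count extra time as extra product: Thursday's and Saturday's are asked at 20 min, twice the last reading of the earlier runs, and I want the single ring there by hand.

in all of them: starting material 0.61 M

| flask | protic impurity | remark | time |
|---|---|---|---|
| elm | 0.086 M | run made earlier |  |
| alder | 0.18 M | run made earlier |  |
| cedar | 0.21 M | run made earlier |  |
| Thursday's | 0.120 M |  | 20 min |
| Saturday's | 0.240 M |  | 20 min |

| run | time / min | open trimer / % | starting material / % | ring dimer / % | single ring / % | open dimer / % |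
|---|---|---|---|---|---|---|
| elm | 0.833 | 6.2 | 33.5 | 1.6 | 42.1 | 11.6 |
| elm | 2.50 | 11.4 | 5.7 | 5.8 | 63.9 | 7.1 |
| elm | 5.00 | 11.5 | 0.3 | 8.5 | 67.9 | 3.7 |
| elm | 8.00 | 12.2 | 0.1 | 10.3 | 68.6 | 2.0 |
| elm | 10.0 | 11.8 | 0 | 11.2 | 68.9 | 1.2 |
| alder | 0.833 | 6.2 | 31.4 | 0.8 | 40.3 | 10.6 |
| alder | 2.50 | 10.5 | 5.2 | 4.5 | 59.1 | 6.8 |
| alder | 5.00 | 10.8 | 0.6 | 8.3 | 63.3 | 3.6 |
| alder | 8.00 | 10.5 | 0 | 9.6 | 63.9 | 2.0 |
| alder | 10.0 | 10.6 | 0.4 | 10.7 | 63.4 | 1.2 |
| cedar | 2.00 | 9.2 | 7.5 | 4.0 | 55.5 | 7.5 |
| cedar | 4.00 | 10.1 | 1.0 | 7.2 | 61.4 | 4.8 |
| cedar | 6.00 | 10.3 | 0 | 8.5 | 61.7 | 3.2 |
| cedar | 8.00 | 10.5 | 0.4 | 9.9 | 62.4 | 1.6 |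
| cedar | 10.0 | 10.0 | 0.3 | 10.2 | 62.4 | 1.2 |

(each reading ± 0.3 percentage points)

- which of these there is most of at the end, counted by the starting material in it, Thursday's (single ring / ring dimer / open trimer / open dimer)
- which of these there is most of at the end, counted by the starting material in it, Saturday's (single ring / ring dimer / open trimer / open dimer)
- how much there is at the end of the one of these that leads, in percent of the starting material charged: Thursday's
- how much there is at the end of the one of these that leads, in percent of the starting material charged: Saturday's

- in percentages every species weighs as the starting material in it: one open dimer or ring dimer counts as two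
- in percentages every species weighs as the starting material in it: one open trimer counts as three

1. In the elm run, from 8.00 min to 10.0 min, the open dimer falls by 0.8 percentage points and the ring dimer rises by 0.9 points, while the single ring moves by 0.3 points against a scatter of 0.3 points, so I treat the single ring as flat and take its late readings for the end.

2. The cedar run has more protic impurity than the other two, yet its last reading has 62.4 % single ring against 10.2 % ring dimer and 10.0 % open trimer, so I expect the single ring to lead in both flasks.

3. From the elm run to the cedar run, the last readings of single ring, taken as fractions of the charge and set against the protic impurity, give a slope of 0.524 M⁻¹.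

4. Counted from the elm run, that line gives 67.1 % for Thursday's and 60.8 % for Saturday's.

5. The weak link is that each end of the line rests on one reading, so I reforge it with the mean of the last two readings: 68.8 % for the elm run and 62.4 % for the cedar run. This gives 0.512 M⁻¹, the quantity I carry: the fall per molar, the fraction of the charge lost from the single ring plateau for each molar of protic impurity, at this charge of starting material. The alder run, unused so far, stands at 63.7 % against 63.9 % from the line. I commit to 67.0 % for Thursday's and 60.9 % for Saturday's, the latter lying beyond the cedar run.

The forecast names single ring for Thursday's at 67.1 % (range 66.2 % to 68 %) and single ring for Saturday's at 60.7 % (range 59.3 % to 61.9 %), reasoning that “The impurity seems to consume starting material stoichiometrically”. My line is a different reckoning with slightly different numbers.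

The flask gives single ring at 66.8 % in Thursday's and single ring at 60.8 % in Saturday's.

    starting material → single ring (k = 0.840 min⁻¹)
    starting material + open dimer → open trimer (k = 1.90 M⁻¹ min⁻¹)
    open dimer → ring dimer (k = 0.230 min⁻¹)
    starting material + protic impurity → quenched substrate (k = 1.40 M⁻¹ min⁻¹)
    2 starting material → open dimer (k = 0.440 M⁻¹ min⁻¹)

Between these two flasks the fall per molar comes to 0.506 M⁻¹, beside my 0.512 M⁻¹. At the start of Saturday's, starting material goes faster to single ring, with 0.84 min⁻¹, than to quenched substrate, with 0.336 min⁻¹, the constant of that step times the charged protic impurity. Saturday's ends with 18.1 % quenched substrate, against 9.70 % in Thursday's. For the neighbour of Thursday's charged with 0.048 M of protic impurity, the fall per molar gives 70.7 %, and that flask holds 70.9 % single ring.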